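Ring numbering used throughout: C1(=CH2)–C2=C3–C4(CH3)2–C5(O-acyl)–C6–C7–C8(CH3)=C9–C10–C11 (eleven-membered carbocycle).
Retrosynthetic cuts: first the C5–O acyl bond (vanillate). Then the diene is traced back to a C2 ketone (C1=CH2 by α-methylenation, C2=C3 by elimination of a C2–O group). Last, C10–C11 is cut with re-formation of C2–C8.
Enabling feature: with C=O at C2 the ring is an (E)-cycloundec-5-enone, in which C2=O and C8=C9 are linked through C1, C11 and C10. This is the retron of the oxy-Cope ring enlargement of a trans-1,2-divinylcycloheptanol whose seven-membered ring is C2–C3–C4–C5–C6–C7–C8.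
Forward order of rings: tetrahydrofuran (bromoetherification of linalool); seven-membered ring (Claisen ring enlargement to karahanaenone, which already holds C4(CH3)2, the C5 oxygen and the C8 methyl); then C2=O, C8-vinyl and C2-vinyl; eleven-membered ring (key step); diene; ester.
Stereochemistry: C5 (R) comes from reagent-controlled reduction of the achiral ketone with (+)-DIP-Cl. E C8=C9 comes from the chair transition state of the trans-divinyl carbinol. E C2=C3 comes from the palladium-mediated elimination.

Key step: step 10

Remark 1: C8 is created in the chlorination without control relative to remote C5. Every compound from the chloro ketone to the divinyl carbinol and its alkoxide is therefore a pair of isomers. They differ in the sense of C8, and of C2 which follows C8, relative to C5. Names and SMILES show one series. The other series reacts alike, and both end in the same ring-enlarged ketone, in which C2 and C8 are trigonal.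
Remark 2: racemic linalool suffices, because its only stereocentre disappears in step 2.

Step 1
Reactants: 1 (±)-linalool (3,7-dimethylocta-1,6-dien-3-ol)
Product: 2 2-(2-bromopropan-2-yl)-5-methyl-5-vinyltetrahydrofuran (racemic cis/trans mixture)
Conditions: NBS, CH2Cl2, 0 °C
Reagents that add atoms: N-bromosuccinimide, O=C1CCC(=O)N1Br
Why: Bromoetherification: the bromonium ion forms on the more electron-rich trisubstituted alkene and the tertiary hydroxyl closes 5-exo, leaving the vinyl group untouched; the ring stereocentres need no control because they are lost in step 2.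

Step 2
Reactants: 2 2-(2-bromopropan-2-yl)-5-methyl-5-vinyltetrahydrofuran
Product: 4 karahanaenone (2,2,5-trimethylcyclohept-4-en-1-one), via enol ether 3 (not isolated)
Conditions: 2,4,6-collidine, reflux (ca. 170 °C)
Reagents that add atoms: none
Why: E2 loss of HBr toward the ring C–H gives the allyl vinyl ether 3, which at this temperature undergoes a Claisen rearrangement that enlarges the five-membered ether to the seven-membered ketone and lays down C5=O, C4(CH3)2, C3H2 and the C2=C8(CH3) alkene in the order needed.

Step 3
Reactants: 4 karahanaenone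
Product: 5 (1R)-2,2,5-trimethylcyclohept-4-en-1-ol
Conditions: (+)-DIP-Cl, THF, −25 °C to rt; HN(CH2CH2OH)2, Et2O
Reagents that add atoms: none
Why: Asymmetric β-hydride transfer from DIP-Cl through the boat-like six-membered transition state, a reduction that works best with ketones flanked by a quaternary carbon (2,2-dimethylcycloalkanones): the C4 side acts as the large group, so the (+)-reagent should deliver the R alcohol and thereby set C5, while the alkene is inert to the reagent.

Step 4
Reactants: 5 (1R)-2,2,5-trimethylcyclohept-4-en-1-ol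
Product: 6 tert-butyl(dimethyl){[(1R)-2,2,5-trimethylcyclohept-4-en-1-yl]oxy}silane
Conditions: TBSOTf, 2,6-lutidine, CH2Cl2, 0 °C
Reagents that add atoms: tert-butyldimethylsilyl triflate, CC(C)(C)[Si](C)(C)OS(=O)(=O)C(F)(F)F
Why: Silylation with the triflate is chosen because the carbinol is neopentylic; the TBS ether should survive borane, Grignard reagents, KH, LDA and Pd(0) later on.

Step 5
Reactants: 6 TBS ether of 5
Product: 8 (5R)-5-[(tert-butyldimethylsilyl)oxy]-2,6,6-trimethylcycloheptan-1-ol (OH and 2-CH3 trans; both facial isomers), via alkylborane 7 (not isolated)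
Conditions: BH3·THF, THF, 0 °C to rt; NaOH, H2O2, 0 °C
Reagents that add atoms: hydrogen peroxide, OO
Why: Hydroboration–oxidation: boron goes to the less substituted alkene carbon C2 and hydrogen to C8 (syn addition), so oxygen ends at C2; the two new stereocentres are removed in steps 6 and 7 and need no control.

Step 6
Reactants: 8 (5R)-5-silyloxy-2,6,6-trimethylcycloheptan-1-ol
Product: 9 (5R)-5-[(tert-butyldimethylsilyl)oxy]-2,6,6-trimethylcycloheptan-1-one (C2 epimers)
Conditions: Dess–Martin periodinane, CH2Cl2, rt
Reagents that add atoms: none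
Why: Dess–Martin oxidation of a secondary alcohol under near-neutral conditions that leave the silyl ether intact.

Step 7
Reactants: 9 (5R)-5-silyloxy-2,6,6-trimethylcycloheptan-1-one
Product: 10 (2R,5R)-5-[(tert-butyldimethylsilyl)oxy]-2-chloro-2,6,6-trimethylcycloheptan-1-one (see remark 1)
Conditions: SO2Cl2, CH2Cl2, 0 °C to rt
Reagents that add atoms: sulfuryl chloride, ClS(Cl)(=O)=O
Why: Electrophilic α-chlorination through the more substituted enol (C2=C8), the regiochemistry known for 2-methylcycloalkanones and reinforced here by the neopentylic, slowly enolising C3.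

Step 8
Reactants: 10 chloro ketone; 11 vinylmagnesium bromide
Product: 13 (2R,5R)-5-[(tert-butyldimethylsilyl)oxy]-2,6,6-trimethyl-2-vinylcycloheptan-1-one, via chlorohydrin alkoxide 12 (not isolated)
Conditions: CH2=CHMgBr (1.05 equiv), THF, −78 °C to rt; then toluene, 80 °C
Reagents that add atoms: none
Why: 1,2-Addition anti to the C–Cl bond (polar Felkin–Anh) gives the halomagnesium chlorohydrin 12 with vinyl antiperiplanar to chloride, and warming triggers the semipinacol-type 1,2-vinyl shift with inversion at C8, the established way from 2-chlorocycloalkanones to 2-vinylcycloalkanones.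

Step 9
Reactants: 13 2-methyl-2-vinyl ketone; 11 vinylmagnesium bromide
Product: 14 (1S,2R,5R)-5-[(tert-butyldimethylsilyl)oxy]-2,6,6-trimethyl-1,2-divinylcycloheptan-1-ol (vinyl groups trans)
Conditions: CH2=CHMgBr, anhydrous CeCl3, THF, −78 °C; aq NH4Cl; chromatography
Reagents that add atoms: none
Why: Organocerium 1,2-addition (no enolisation of the hindered ketone): in a Felkin–Anh arrangement the C8–vinyl bond stands perpendicular to the carbonyl plane (π(C=C)/π*(C=O) overlap, smaller A value than methyl), so the reagent should enter anti to it and set C2 with the two vinyl groups trans; any cis carbinol is removed by chromatography.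

Step 10
Reactants: 14 trans-1,2-divinylcycloheptanol
Product: 17 (5E,9R)-9-[(tert-butyldimethylsilyl)oxy]-6,10,10-trimethylcycloundec-5-en-1-one, via potassium alkoxide 15 (not isolated), via potassium enolate 16 (not isolated)
Conditions: KH, 18-crown-6, THF, 0 °C to rt; aq NH4Cl
Reagents that add atoms: none
Why: KH with 18-crown-6 turns 14 into the dissociated alkoxide 15, in which the oxyanion weakens the adjacent C2–C8 bond, and the 3-oxido-1,5-diene C11=C1–C2(O−)–C8–C9=C10 undergoes a concerted [3,3]-sigmatropic shift (anionic oxy-Cope rearrangement; closest known case: the six-to-ten enlargement of 1,2-divinylcyclohexanols to (E)-cyclodec-5-enones). The eleven-membered ring is not closed end to end: C10–C11 forms between two vinyl termini that the seven-membered ring already holds within reach while the shared C2–C8 bond breaks, i.e. a four-carbon ring enlargement. No sp3 stereocentre is created, C2 and C8 become trigonal and C5 with its silyl ether is a spectator, so the only new stereo-element is the C8=C9 geometry. Because the vinyl groups are trans, the chair transition state carries both ring bonds (C2–C3 and C8–C7) pseudo-equatorial and O− and CH3 pseudo-axial, which places C7 trans to C10 and should give the E alkene; this E/Z selectivity is the one the step needs and it is secured by the relative configuration purified in step 9. Formation of the delocalised, regiodefined C1=C2 enolate 16 makes the rearrangement irreversible, and protonation gives 17.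

Step 11
Reactants: 17 (E)-cycloundec-5-enone
Product: 21 (5E,9R)-9-[(tert-butyldimethylsilyl)oxy]-6,10,10-trimethyl-2-methylidenecycloundec-5-en-1-one, via lithium enolate 18 (not isolated), via Mannich base 19 (not isolated), via methiodide 20 (not isolated)
Conditions: LDA, THF, −78 °C; CH2=NMe2+ I−, −78 °C to rt; MeI, CH2Cl2, rt; DBU, CH2Cl2, rt
Reagents that add atoms: Eschenmoser's salt, C=[N+](C)C.[I-]
Why: Kinetic deprotonation takes place at C1 because C3 is neopentylic; Mannich reaction of the enolate with Eschenmoser's salt followed by quaternisation and E1cB loss of trimethylamine is the standard α-methylenation of ketones.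

Step 12
Reactants: 21 α-methylene ketone
Product: 22 (5E,9R)-9-[(tert-butyldimethylsilyl)oxy]-6,10,10-trimethyl-2-methylidenecycloundec-5-en-1-ol (both carbinol epimers)
Conditions: NaBH4, CeCl3·7H2O, MeOH, −78 °C to 0 °C
Reagents that add atoms: none
Why: Luche reduction: the cerium-modified borohydride attacks the enone 1,2; both C2 epimers are acceptable because C2 becomes trigonal again in step 14.

Step 13
Reactants: 22 allylic alcohol
Product: 23 acetate of 22
Conditions: Ac2O, pyridine, DMAP (cat.), CH2Cl2, rt
Reagents that add atoms: acetic anhydride, CC(=O)OC(C)=O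
Why: DMAP-catalysed acetylation of the secondary allylic alcohol provides the leaving group for palladium.

Step 14
Reactants: 23 allylic acetate
Product: 24 tert-butyl(dimethyl){[(1R,3E,8E)-2,2,9-trimethyl-5-methylidenecycloundeca-3,8-dien-1-yl]oxy}silane
Conditions: Pd(PPh3)4 (5 mol %), Et3N, 1,4-dioxane, reflux
Reagents that add atoms: none
Why: Palladium(0)-catalysed 1,4-elimination of an allylic acetate (Tsuji–Trost ionisation, then loss of a β-hydrogen): in the η3-allyl complex over CH2–C1–C2 the only hydrogens next to an allyl terminus are those at C3, acetate return is reversible, and hydrogen is lost from the rotamer with the bulky C4 anti to C1, which should give the E C2=C3 alkene conjugated with the exocyclic methylene.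

Step 15
Reactants: 24 silyl ether of the trienol
Product: 25 (1R,3E,8E)-2,2,9-trimethyl-5-methylidenecycloundeca-3,8-dien-1-ol
Conditions: TBAF, THF, 50 °C
Reagents that add atoms: none
Why: Fluoride-induced cleavage of the hindered silyl ether (warming needed); the triene has no fluoride-sensitive group and C5 keeps its configuration because its C–O bond is not touched.

Step 16
Reactants: 26 vanillic acid (4-hydroxy-3-methoxybenzoic acid)
Product: 28 4-[(tert-butyldimethylsilyl)oxy]-3-methoxybenzoic acid, via bis-silyl derivative 27 (not isolated)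
Conditions: TBSCl (2.5 equiv), imidazole, DMF, rt; then AcOH–THF–H2O, rt
Reagents that add atoms: tert-butyldimethylsilyl chloride, CC(C)(C)[Si](C)(C)Cl
Why: Exhaustive silylation of phenol and acid followed by selective hydrolysis of the far more labile silyl ester leaves only the phenol masked.

Step 17
Reactants: 28 silyl-protected vanillic acid
Product: 29 4-[(tert-butyldimethylsilyl)oxy]-3-methoxybenzoyl chloride
Conditions: (COCl)2, DMF (cat.), CH2Cl2, 0 °C to rt
Reagents that add atoms: oxalyl chloride, ClC(=O)C(=O)Cl
Why: Vilsmeier-type activation with oxalyl chloride and catalytic DMF gives the acid chloride under conditions that an aryl silyl ether tolerates.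

Step 18
Reactants: 25 trienol; 29 protected vanilloyl chloride
Product: 30 (1R,3E,8E)-2,2,9-trimethyl-5-methylidenecycloundeca-3,8-dien-1-yl 4-[(tert-butyldimethylsilyl)oxy]-3-methoxybenzoate
Conditions: Et3N, DMAP, toluene, 60 °C
Reagents that add atoms: none
Why: DMAP-mediated acylation through the N-acylpyridinium salt, the method of choice for a neopentylic secondary alcohol; the C5–O bond and hence the R configuration are retained, and the silyl-masked phenol can neither compete nor transfer an acyl group.

Step 19
Reactants: 30 silyl-protected ester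
Product: 31 target, (1R,3E,8E)-2,2,9-trimethyl-5-methylidenecycloundeca-3,8-dien-1-yl 4-hydroxy-3-methoxybenzoate
Conditions: TBAF, AcOH, THF, 0 °C
Reagents that add atoms: none
Why: Aryl silyl ethers are cleaved rapidly by buffered fluoride at low temperature, conditions under which the hindered benzoate and the triene should remain intact.

Compound list
1 | (±)-linalool, 3,7-dimethylocta-1,6-dien-3-ol | C=CC(C)(O)CCC=C(C)C | starting material
2 | 2-(2-bromopropan-2-yl)-5-methyl-5-vinyltetrahydrofuran (racemic cis/trans mixture) | C=CC1(C)CCC(O1)C(C)(C)Br | intermediate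
3 | 2-methyl-5-(propan-2-ylidene)-2-vinyltetrahydrofuran (formed in situ) | C=CC1(C)CCC(=C(C)C)O1 | intermediate
4 | karahanaenone, 2,2,5-trimethylcyclohept-4-en-1-one | CC1=CCC(C)(C)C(=O)CC1 | intermediate
5 | (1R)-2,2,5-trimethylcyclohept-4-en-1-ol | CC1=CCC(C)(C)[C@H](O)CC1 | intermediate
6 | tert-butyl(dimethyl){[(1R)-2,2,5-trimethylcyclohept-4-en-1-yl]oxy}silane | CC1=CCC(C)(C)[C@H](O[Si](C)(C)C(C)(C)C)CC1 | intermediate
7 | monoalkylborane from 6, boron at C2 (formed in situ) | BC1CC(C)(C)[C@H](O[Si](C)(C)C(C)(C)C)CCC1C | intermediate
8 | (5R)-5-[(tert-butyldimethylsilyl)oxy]-2,6,6-trimethylcycloheptan-1-ol (OH/2-CH3 trans, both facial isomers) | OC1CC(C)(C)[C@H](O[Si](C)(C)C(C)(C)C)CCC1C | intermediate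
9 | (5R)-5-[(tert-butyldimethylsilyl)oxy]-2,6,6-trimethylcycloheptan-1-one (C2 epimers) | O=C1CC(C)(C)[C@H](O[Si](C)(C)C(C)(C)C)CCC1C | intermediate
10 | (2R,5R)-5-[(tert-butyldimethylsilyl)oxy]-2-chloro-2,6,6-trimethylcycloheptan-1-one (and its 2S epimer, remark 1) | O=C1CC(C)(C)[C@H](O[Si](C)(C)C(C)(C)C)CC[C@@]1(C)Cl | intermediate
11 | vinylmagnesium bromide | C=C[Mg]Br | starting material
12 | bromomagnesium alkoxide of the chlorohydrin, C2-vinyl trans to C8-Cl (formed in situ) | C=C[C@]1([O-])CC(C)(C)[C@H](O[Si](C)(C)C(C)(C)C)CC[C@@]1(C)Cl.[Mg+2].[Br-] | intermediate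
13 | (2R,5R)-5-[(tert-butyldimethylsilyl)oxy]-2,6,6-trimethyl-2-vinylcycloheptan-1-one | O=C1CC(C)(C)[C@H](O[Si](C)(C)C(C)(C)C)CC[C@]1(C)C=C | intermediate
14 | (1S,2R,5R)-5-[(tert-butyldimethylsilyl)oxy]-2,6,6-trimethyl-1,2-divinylcycloheptan-1-ol (vinyl groups trans) | C=C[C@@]1(O)CC(C)(C)[C@H](O[Si](C)(C)C(C)(C)C)CC[C@]1(C)C=C | intermediate
15 | potassium alkoxide of 14 (formed in situ) | C=C[C@@]1([O-])CC(C)(C)[C@H](O[Si](C)(C)C(C)(C)C)CC[C@]1(C)C=C.[K+] | intermediate
16 | potassium C1=C2 enolate of 17, C3 trans to C11 (formed in situ) | [K+].[O-]/C1=C\CC/C=C(C)/CC[C@@H](O[Si](C)(C)C(C)(C)C)C(C)(C)C1 | intermediate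
17 | (5E,9R)-9-[(tert-butyldimethylsilyl)oxy]-6,10,10-trimethylcycloundec-5-en-1-one | O=C1CC(C)(C)[C@H](O[Si](C)(C)C(C)(C)C)CC/C(C)=C/CCC1 | intermediate
18 | lithium C1=C2 enolate of 17 (formed in situ) | [Li+].[O-]C1=CCC/C=C(C)/CC[C@@H](O[Si](C)(C)C(C)(C)C)C(C)(C)C1 | intermediate
19 | 2-[(dimethylamino)methyl] derivative of 17 (Mannich base at C1, formed in situ) | O=C1CC(C)(C)[C@H](O[Si](C)(C)C(C)(C)C)CC/C(C)=C/CCC1CN(C)C | intermediate
20 | methiodide of 19 (formed in situ) | O=C1CC(C)(C)[C@H](O[Si](C)(C)C(C)(C)C)CC/C(C)=C/CCC1C[N+](C)(C)C.[I-] | intermediate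
21 | (5E,9R)-9-[(tert-butyldimethylsilyl)oxy]-6,10,10-trimethyl-2-methylidenecycloundec-5-en-1-one | C=C1C(=O)CC(C)(C)[C@H](O[Si](C)(C)C(C)(C)C)CC/C(C)=C/CC1 | intermediate
22 | (5E,9R)-9-[(tert-butyldimethylsilyl)oxy]-6,10,10-trimethyl-2-methylidenecycloundec-5-en-1-ol (both carbinol epimers) | C=C1C(O)CC(C)(C)[C@H](O[Si](C)(C)C(C)(C)C)CC/C(C)=C/CC1 | intermediate
23 | acetate of 22 | C=C1C(OC(C)=O)CC(C)(C)[C@H](O[Si](C)(C)C(C)(C)C)CC/C(C)=C/CC1 | intermediate
24 | tert-butyl(dimethyl){[(1R,3E,8E)-2,2,9-trimethyl-5-methylidenecycloundeca-3,8-dien-1-yl]oxy}silane | C=C1/C=C/C(C)(C)[C@H](O[Si](C)(C)C(C)(C)C)CC/C(C)=C/CC1 | intermediate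
25 | (1R,3E,8E)-2,2,9-trimethyl-5-methylidenecycloundeca-3,8-dien-1-ol | C=C1/C=C/C(C)(C)[C@H](O)CC/C(C)=C/CC1 | intermediate
26 | vanillic acid | COc1cc(C(=O)O)ccc1O | starting material
27 | tert-butyldimethylsilyl 4-[(tert-butyldimethylsilyl)oxy]-3-methoxybenzoate (formed in situ) | COc1cc(C(=O)O[Si](C)(C)C(C)(C)C)ccc1O[Si](C)(C)C(C)(C)C | intermediate
28 | 4-[(tert-butyldimethylsilyl)oxy]-3-methoxybenzoic acid | COc1cc(C(=O)O)ccc1O[Si](C)(C)C(C)(C)C | intermediate
29 | 4-[(tert-butyldimethylsilyl)oxy]-3-methoxybenzoyl chloride | COc1cc(C(=O)Cl)ccc1O[Si](C)(C)C(C)(C)C | intermediate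
30 | (1R,3E,8E)-2,2,9-trimethyl-5-methylidenecycloundeca-3,8-dien-1-yl 4-[(tert-butyldimethylsilyl)oxy]-3-methoxybenzoate | C=C1/C=C/C(C)(C)[C@H](OC(=O)c2ccc(O[Si](C)(C)C(C)(C)C)c(OC)c2)CC/C(C)=C/CC1 | intermediate
31 | (1R,3E,8E)-2,2,9-trimethyl-5-methylidenecycloundeca-3,8-dien-1-yl 4-hydroxy-3-methoxybenzoate | C=C1/C=C/C(C)(C)[C@H](OC(=O)c2ccc(O)c(OC)c2)CC/C(C)=C/CC1 | target

Total step count: 19. Longest linear sequence: 17 steps (steps 1–15, 18 and 19, from 1 to 31).

Steps most likely to fail

Step 9. The ketone is flanked by the quaternary C8 and the neopentylic C3, and methyl and vinyl differ little in size. The facial selectivity of the addition may therefore be low, or may favour entry syn to the vinyl group.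
- The fallback sets out from 13 and returns at 14. It brings in oxygen instead of carbon from the preferred face.
- Wittig methylenation of 13 (Ph3PCH3Br, KOt-Bu, toluene, 90 °C) would give the exocyclic methylene compound F1.
- m-CPBA (NaHCO3, CH2Cl2, 0 °C) should epoxidise the more electron-rich 1,1-disubstituted alkene in preference to the vinyl group. Attack from the face that a carbon nucleophile prefers now places oxygen there, which gives the opposite sense at C2 in the spiro-epoxide F2.
- Excess dimethylsulfonium methylide (Me3SI, n-BuLi, THF, −10 °C to rt) opens the epoxide at its CH2 group. The betaine loses dimethyl sulfide and gives the vinyl carbinol 14.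

Step 8. Three processes may compete with the vinyl shift: dehydrochlorination of the tertiary chloride by the basic Grignard reagent, migration of the C2–C3 ring bond (ring contraction) from a conformer with equatorial chloride, and epoxide closure after addition syn to chloride.
- The fallback sets out from 9 and returns at 13. It builds the vinyl group from acetaldehyde.
- Thermodynamic silylation (TMSI, (Me3Si)2NH, CH2Cl2, −20 °C to rt) would give the tetrasubstituted silyl enol ether F3.
- Mukaiyama aldol addition to acetaldehyde (TiCl4, CH2Cl2, −78 °C) creates the quaternary C8 in the aldol F4.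
- Dehydration with Martin sulfurane (CH2Cl2, rt) can only proceed toward the CH3 group, because C8 bears no hydrogen. It leads to 13.

Step 14. Ionisation of the hindered acetate may be slow, E/Z control in the hydrogen loss may be incomplete, and palladium hydride may isomerise the diene.
- The fallback sets out from 21, bypasses 22 and 23, and returns at 24. It replaces the elimination by reduction of a C–O bond.
- Ketone 21 is deprotonated at C3, the only α-position that bears hydrogen (KHMDS, THF, −78 °C). Trapping with Comins' reagent would give the dienyl triflate F5 from the enolate that has oxygen cis to the bulky C4, i.e. C1 trans to C4.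
- Palladium-catalysed formate reduction (Pd(OAc)2, PPh3, HCO2H, n-Bu3N, DMF, 60 °C) exchanges triflate for hydrogen with retention of the alkene geometry and gives 24.

Further compounds
F1 | step 9 | 1-methylidene analogue of 13, tert-butyl{[(1R,5R)-2,2,5-trimethyl-4-methylidene-5-vinylcycloheptyl]oxy}dimethylsilane | C=C1CC(C)(C)[C@H](O[Si](C)(C)C(C)(C)C)CC[C@]1(C)C=C
F2 | step 9 | spiro-epoxide (1-oxaspiro[2.6]nonane) from F1, epoxide oxygen cis to the C8 vinyl group | C1O[C@@]12CC(C)(C)[C@H](O[Si](C)(C)C(C)(C)C)CC[C@]2(C)C=C
F3 | step 8 | C2=C8 trimethylsilyl enol ether of 9 | CC1=C(O[Si](C)(C)C)CC(C)(C)[C@H](O[Si](C)(C)C(C)(C)C)CC1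
F4 | step 8 | (5R)-5-[(tert-butyldimethylsilyl)oxy]-2-(1-hydroxyethyl)-2,6,6-trimethylcycloheptan-1-one (isomers at C2 and the carbinol carbon) | O=C1CC(C)(C)[C@H](O[Si](C)(C)C(C)(C)C)CCC1(C)C(C)O
F5 | step 14 | C2 enol triflate of 21 (C2=C3, C1 trans to C4) | C=C1/C(OS(=O)(=O)C(F)(F)F)=C/C(C)(C)[C@H](O[Si](C)(C)C(C)(C)C)CC/C(C)=C/CC1
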